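**Assumption:** the SMILES is taken literally (a nine-carbon chain, numbered C1′–C9′ from the bis-benzylic carbon); it reads as (2S)-flavanone, (1′S), (7′R) and a 2′E alkene.

**Retrosynthetic overview**
1. C-ring last: (2S) comes from a Rh-catalysed asymmetric 1,4-arylation of chromone 30 (C2–aryl bond), followed by global desilylation.
2. C1′–C2′ bond and (1′S): chiral-biphenol-catalysed addition of (E)-alkenylboronate 14 to the o-quinone methide of 7-hydroxychromone 27.
3. Chain C2′–C9′ with (7′R): alkyne from δ-lactone 9, made by two consecutive ring expansions: cyclobutanone → (R)-2-substituted cyclopentanone 8 (enantioselective diazoalkane insertion, a C→C 1,2-shift) → lactone (Baeyer–Villiger).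
4. A ring: resorcinol → 1,3,5-trioxygenated arene by Ir C–H borylation/oxidation; the C8 and C4a carbons by two directed ortho-lithiations in one pot; all three 4-hydroxyphenyl groups from 4-iodophenol.
5. Ring order: cyclopentanone (step 4) → δ-lactone (step 5, reopened in step 7) → chromone pyranone (step 15) → flavanone C-ring (step 19).

**Route**

Step 1
Reactants: 1 4-iodophenol
Product: 2 (4-iodophenoxy)tri(propan-2-yl)silane
Conditions: TIPSCl, imidazole, DMF, rt
Reagents that add atoms: chlorotri(propan-2-yl)silane CC(C)[Si](Cl)(C(C)C)C(C)C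
Why: O-silylation gives a bulky aryl silyl ether that survives organometallics, carbonate and mild acid and serves as the source of all three 4-oxyphenyl units.

Step 2
Reactants: 2 (4-iodophenoxy)tri(propan-2-yl)silane; 3 prop-2-en-1-ol
Product: 4 3-{4-[tri(propan-2-yl)silyloxy]phenyl}propanal
Conditions: Pd(OAc)2 (2 mol%), n-Bu4NCl, NaHCO3, DMF, 45 °C
Reagents that add atoms: none
Why: Jeffery-type Heck arylation of allyl alcohol, in which β-hydride elimination toward the carbinol carbon and tautomerisation give the saturated aldehyde (C9′–C8′–C7′).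

Step 3
Reactants: 4 3-{4-[tri(propan-2-yl)silyloxy]phenyl}propanal
Product: 5 (3-{4-[tri(propan-2-yl)silyloxy]phenyl}propylidene)hydrazine
Conditions: N2H4·H2O (10 equiv), EtOH, 0 °C → rt; used crude
Reagents that add atoms: hydrazine NN
Why: Hydrazone condensation, with excess hydrazine suppressing azine formation.

Step 4
Reactants: 5 (3-{4-[tri(propan-2-yl)silyloxy]phenyl}propylidene)hydrazine; 6 cyclobutanone
Product: 8 (2R)-2-(2-{4-[tri(propan-2-yl)silyloxy]phenyl}ethyl)cyclopentan-1-one, via diazoalkane 7 (not isolated)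
Conditions: activated MnO2, MgSO4, toluene, −20 °C, cold filtration; filtrate added to 6 (1.5 equiv), Sc(OTf)3 (10 mol%), chiral tris(oxazoline) ligand (12 mol%), toluene, −78 °C
Reagents that add atoms: none
Why: Proposed new method: Sc(III)–chiral tris(oxazoline)-catalysed enantioselective insertion of the non-stabilised alkyl diazomethane 7 into cyclobutanone (Tiffeneau–Demjanov-type ring expansion), in which the diazo carbon adds through one enantioface to the Sc-bound C=O and the ring C–C bond anti to N2+ then shifts 1,2 onto it with loss of N2 (strain release, so only one insertion), making it C2 and fixing (R) at −78 °C where the α-centre does not enolise; the closest known reaction type is the Sc-catalysed enantioselective insertion of aryldiazomethanes into cycloalkanones together with the racemic Sc(OTf)3-catalysed homologation with alkyl diazomethanes, and the ligand enantiomer that gives (R) is fixed by comparison with auxiliary-derived 8.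

Step 5
Reactants: 8 (2R)-2-(2-{4-[tri(propan-2-yl)silyloxy]phenyl}ethyl)cyclopentan-1-one
Product: 9 (6R)-6-(2-{4-[tri(propan-2-yl)silyloxy]phenyl}ethyl)oxan-2-one
Conditions: m-CPBA, NaHCO3, CH2Cl2, 0 °C → rt
Reagents that add atoms: 3-chloroperoxybenzoic acid OOC(=O)c1cccc(Cl)c1
Why: Baeyer–Villiger ring expansion in which the more substituted C2 migrates to oxygen with retention, so the (R)-ketone gives the (6R)-δ-lactone holding C3′–C7′ with both ends differentiated, the bicarbonate buffer preventing enolisation.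

Step 6
Reactants: 9 (6R)-6-(2-{4-[tri(propan-2-yl)silyloxy]phenyl}ethyl)oxan-2-one
Product: 10 (6R)-6-(2-{4-[tri(propan-2-yl)silyloxy]phenyl}ethyl)oxan-2-ol
Conditions: DIBAL-H (1.1 equiv), CH2Cl2, −78 °C; Rochelle salt
Reagents that add atoms: none
Why: Half-reduction of the lactone to the lactol through the aluminate that is stable at −78 °C.

Step 7
Reactants: 10 (6R)-6-(2-{4-[tri(propan-2-yl)silyloxy]phenyl}ethyl)oxan-2-ol
Product: 11 (3R)-1-{4-[tri(propan-2-yl)silyloxy]phenyl}oct-7-yn-3-ol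
Conditions: dimethyl (1-diazo-2-oxopropyl)phosphonate, K2CO3, MeOH, 0 °C → rt
Reagents that add atoms: dimethyl (1-diazo-2-oxopropyl)phosphonate COP(=O)(OC)C(=[N+]=[N-])C(C)=O
Why: Ohira–Bestmann (Seyferth–Gilbert) homologation of the open hydroxy-aldehyde form of the lactol adds C2′ as a terminal alkyne without touching C7′.

Step 8
Reactants: 11 (3R)-1-{4-[tri(propan-2-yl)silyloxy]phenyl}oct-7-yn-3-ol
Product: 12 tert-butyl(dimethyl){[(3R)-1-{4-[tri(propan-2-yl)silyloxy]phenyl}oct-7-yn-3-yl]oxy}silane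
Conditions: TBSCl, imidazole, DMF, rt
Reagents that add atoms: tert-butyl(chloro)dimethylsilane CC(C)(C)[Si](C)(C)Cl
Why: Silyl protection keeps the secondary alcohol out of the borane and boronate-exchange chemistry that follows.

Step 9
Reactants: 12 tert-butyl(dimethyl){[(3R)-1-{4-[tri(propan-2-yl)silyloxy]phenyl}oct-7-yn-3-yl]oxy}silane
Product: 14 dicyclohexyl [(1E,6R)-6-(tert-butyldimethylsilyloxy)-8-{4-[tri(propan-2-yl)silyloxy]phenyl}oct-1-en-1-yl]boronate, via alkenylborane 13 (not isolated)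
Conditions: Cy2BH (1.1 equiv), THF, 0 °C → rt; then Me3NO (2.1 equiv), rt
Reagents that add atoms: dicyclohexylborane B(C1CCCCC1)C1CCCCC1; trimethylamine N-oxide C[N+](C)(C)[O-]
Why: Syn, anti-Markovnikov hydroboration gives the (E)-alkenylborane, and amine-oxide oxidation of the two B–cyclohexyl bonds (sec-alkyl migrates before alkenyl) leaves an exchangeable dialkoxy (E)-alkenylboronate.

Step 10
Reactants: 15 benzene-1,3-diol
Product: 16 1,3-bis(methoxymethoxy)benzene
Conditions: MOMCl (2.5 equiv), i-Pr2NEt, CH2Cl2, 0 °C → rt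
Reagents that add atoms: chloro(methoxy)methane COCCl
Why: Bis-MOM protection supplies the two directing groups used later for ortho-lithiation.

Step 11
Reactants: 16 1,3-bis(methoxymethoxy)benzene
Product: 18 3,5-bis(methoxymethoxy)phenol, via arylboronate 17 (not isolated)
Conditions: [Ir(OMe)(cod)]2 (1.5 mol%), dtbpy (3 mol%), B2pin2, THF, 80 °C; then aq. H2O2, NaOH, 0 °C
Reagents that add atoms: hydrogen peroxide OO
Why: Sterically controlled Ir-catalysed C–H borylation goes to the only position meta to both substituents, and one-pot oxidation of the C–B bond gives the 1,3,5-trioxygenated ring.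

Step 12
Reactants: 18 3,5-bis(methoxymethoxy)phenol
Product: 19 1-methoxy-3,5-bis(methoxymethoxy)benzene
Conditions: MeI, K2CO3, acetone, reflux
Reagents that add atoms: iodomethane CI
Why: Williamson O-methylation installs the future 5-OMe.

Step 13
Reactants: 19 1-methoxy-3,5-bis(methoxymethoxy)benzene
Product: 23 3-acetyl-4-methoxy-2,6-bis(methoxymethoxy)benzaldehyde, via aryllithium 20 (not isolated), via amino alkoxide 21 (not isolated), via ring-lithiated amino alkoxide 22 (not isolated)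
Conditions: n-BuLi, THF, 0 °C; DMF, −78 °C; s-BuLi, TMEDA, −78 → −40 °C; MeC(O)N(OMe)Me, −78 → 0 °C; aq. NH4Cl
Reagents that add atoms: N,N-dimethylformamide CN(C)C=O; N-methoxy-N-methylacetamide CC(=O)N(C)OC
Why: Two directed ortho-metalations in one pot, the first between the two OMOM groups (future C8 carbon), the DMF adduct then acting as an in situ protected aldehyde (Comins tactic) while the second lithiation occurs at the site flanked by OMOM and OMe and the Weinreb amide stops at the ketone (future C4).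

Step 14
Reactants: 23 3-acetyl-4-methoxy-2,6-bis(methoxymethoxy)benzaldehyde; 2 (4-iodophenoxy)tri(propan-2-yl)silane
Product: 25 1-[3-(hydroxy{4-[tri(propan-2-yl)silyloxy]phenyl}methyl)-6-methoxy-2,4-bis(methoxymethoxy)phenyl]ethan-1-one, via aryl Grignard 24 (not isolated)
Conditions: 2, Mg, THF, rt; added to 23, THF, −78 °C; aq. NH4Cl
Reagents that add atoms: none
Why: Grignard addition is chemoselective for the aldehyde over the hindered, twisted methyl ketone at −78 °C and gives the (racemic) benzhydrol whose centre is later erased in the quinone methide.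

Step 15
Reactants: 25 1-[3-(hydroxy{4-[tri(propan-2-yl)silyloxy]phenyl}methyl)-6-methoxy-2,4-bis(methoxymethoxy)phenyl]ethan-1-one
Product: 27 8-(ethoxy{4-[tri(propan-2-yl)silyloxy]phenyl}methyl)-7-hydroxy-5-methoxy-4H-chromen-4-one, via enaminone 26 (not isolated)
Conditions: Me2NCH(OMe)2, toluene, 95 °C; evaporate; HCl (2 M in EtOH), 45 °C
Reagents that add atoms: N,N-dimethylformamide dimethyl acetal COC(OC)N(C)C; ethanol CCO
Why: Enaminone formation then acid-mediated MOM cleavage and cyclocondensation, in which only the phenol ortho to the acyl group can close the chromone (fixing 5-OMe/7-OH/8-C), while the ionisable benzhydrol is solvolysed to the ethyl ether, a storable o-quinone methide precursor.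

Step 16
Reactants: 27 8-(ethoxy{4-[tri(propan-2-yl)silyloxy]phenyl}methyl)-7-hydroxy-5-methoxy-4H-chromen-4-one; 14 dicyclohexyl [(1E,6R)-6-(tert-butyldimethylsilyloxy)-8-{4-[tri(propan-2-yl)silyloxy]phenyl}oct-1-en-1-yl]boronate
Product: 29 8-[(1S,2E,7R)-7-(tert-butyldimethylsilyloxy)-1,9-bis{4-[tri(propan-2-yl)silyloxy]phenyl}non-2-en-1-yl]-7-hydroxy-5-methoxy-4H-chromen-4-one, via o-quinone methide 28 (not isolated)
Conditions: (R)-3,3′-Br2-BINOL (15 mol%), 4 Å MS, PhCF3, 40 °C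
Reagents that add atoms: none
Why: Chiral-biphenol-catalysed 1,4-addition of an alkenylboronate to an in situ o-quinone methide (Schaus-type, Petasis-like), in which the boronate exchanges its alkoxides for the BINOL and the 7-OH, ethoxide leaves to give 28, and the E-alkenyl group is delivered inside the chiral boron ate complex to one face of the exocyclic carbon, setting C1′ (S) with the alkene geometry retained (the catalyst enantiomer is the handle if the sense proves opposite).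

Step 17
Reactants: 29 8-[(1S,2E,7R)-7-(tert-butyldimethylsilyloxy)-1,9-bis{4-[tri(propan-2-yl)silyloxy]phenyl}non-2-en-1-yl]-7-hydroxy-5-methoxy-4H-chromen-4-one
Product: 30 8-[(1S,2E,7R)-7-(tert-butyldimethylsilyloxy)-1,9-bis{4-[tri(propan-2-yl)silyloxy]phenyl}non-2-en-1-yl]-5-methoxy-7-[tri(propan-2-yl)silyloxy]-4H-chromen-4-one
Conditions: TIPSOTf, 2,6-lutidine, CH2Cl2, 0 °C
Reagents that add atoms: tri(propan-2-yl)silyl trifluoromethanesulfonate CC(C)[Si](OS(=O)(=O)C(F)(F)F)(C(C)C)C(C)C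
Why: Silylation masks the acidic 7-OH, which would otherwise deactivate the chromone as its phenoxide and protonate aryl–Rh in the next step.

Step 18
Reactants: 2 (4-iodophenoxy)tri(propan-2-yl)silane
Product: 32 {4-[tri(propan-2-yl)silyloxy]phenyl}boronic acid, via aryllithium 31 (not isolated)
Conditions: n-BuLi, THF, −78 °C; B(Oi-Pr)3; aq. NH4Cl
Reagents that add atoms: tri(propan-2-yl) borate CC(C)OB(OC(C)C)OC(C)C
Why: Iodine–lithium exchange and borylation give the B-ring donor.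

Step 19
Reactants: 30 8-[(1S,2E,7R)-7-(tert-butyldimethylsilyloxy)-1,9-bis{4-[tri(propan-2-yl)silyloxy]phenyl}non-2-en-1-yl]-5-methoxy-7-[tri(propan-2-yl)silyloxy]-4H-chromen-4-one; 32 {4-[tri(propan-2-yl)silyloxy]phenyl}boronic acid
Product: 33 (2S)-8-[(1S,2E,7R)-7-(tert-butyldimethylsilyloxy)-1,9-bis{4-[tri(propan-2-yl)silyloxy]phenyl}non-2-en-1-yl]-5-methoxy-2-{4-[tri(propan-2-yl)silyloxy]phenyl}-7-[tri(propan-2-yl)silyloxy]-2,3-dihydro-4H-chromen-4-one
Conditions: [Rh(OH)(cod)]2 (3 mol%), (S)-MeO-F12-BIPHEP (7 mol%), 32 (3 equiv), toluene/H2O, 40 °C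
Reagents that add atoms: none
Why: Hayashi–Miyaura Rh-catalysed asymmetric 1,4-addition to a chromone, in which aryl–Rh inserts C2=C3 on the face set by the ligand (by the (S)-BINAP → (S)-3-arylcyclohexanone model this maps onto 2S, to be confirmed, the other ligand enantiomer being the remedy) and water protonates the Rh enolate under base-free conditions that spare the silyl ethers and override the remote centres.

Step 20
Reactants: 33 (2S)-8-[(1S,2E,7R)-7-(tert-butyldimethylsilyloxy)-1,9-bis{4-[tri(propan-2-yl)silyloxy]phenyl}non-2-en-1-yl]-5-methoxy-2-{4-[tri(propan-2-yl)silyloxy]phenyl}-7-[tri(propan-2-yl)silyloxy]-2,3-dihydro-4H-chromen-4-one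
Product: 34 (2S)-7-hydroxy-8-[(1S,2E,7R)-7-hydroxy-1,9-bis(4-hydroxyphenyl)non-2-en-1-yl]-2-(4-hydroxyphenyl)-5-methoxy-2,3-dihydro-4H-chromen-4-one
Conditions: HF·pyridine, pyridine/THF, 0 °C → rt
Reagents that add atoms: none
Why: Buffered fluoride desilylation removes all five silyl groups without base (no flavanone ring-opening at C2) and without strong acid (no ionisation of the bis-benzylic C1′).

**Compound list**
1 | 4-iodophenol | Oc1ccc(I)cc1 | starting material
2 | (4-iodophenoxy)tri(propan-2-yl)silane | CC(C)[Si](Oc1ccc(I)cc1)(C(C)C)C(C)C | intermediate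
3 | prop-2-en-1-ol | C=CCO | starting material
4 | 3-{4-[tri(propan-2-yl)silyloxy]phenyl}propanal | O=CCCc1ccc(O[Si](C(C)C)(C(C)C)C(C)C)cc1 | intermediate
5 | (3-{4-[tri(propan-2-yl)silyloxy]phenyl}propylidene)hydrazine | NN=CCCc1ccc(O[Si](C(C)C)(C(C)C)C(C)C)cc1 | intermediate
6 | cyclobutanone | O=C1CCC1 | starting material
7 | [4-(3-diazopropyl)phenoxy]tri(propan-2-yl)silane | [N-]=[N+]=CCCc1ccc(O[Si](C(C)C)(C(C)C)C(C)C)cc1 | intermediate
8 | (2R)-2-(2-{4-[tri(propan-2-yl)silyloxy]phenyl}ethyl)cyclopentan-1-one | O=C1CCC[C@@H]1CCc1ccc(O[Si](C(C)C)(C(C)C)C(C)C)cc1 | intermediate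
9 | (6R)-6-(2-{4-[tri(propan-2-yl)silyloxy]phenyl}ethyl)oxan-2-one | O=C1CCC[C@H](CCc2ccc(O[Si](C(C)C)(C(C)C)C(C)C)cc2)O1 | intermediate
10 | (6R)-6-(2-{4-[tri(propan-2-yl)silyloxy]phenyl}ethyl)oxan-2-ol (anomer mixture) | OC1CCC[C@H](CCc2ccc(O[Si](C(C)C)(C(C)C)C(C)C)cc2)O1 | intermediate
11 | (3R)-1-{4-[tri(propan-2-yl)silyloxy]phenyl}oct-7-yn-3-ol | C#CCCC[C@@H](O)CCc1ccc(O[Si](C(C)C)(C(C)C)C(C)C)cc1 | intermediate
12 | tert-butyl(dimethyl){[(3R)-1-{4-[tri(propan-2-yl)silyloxy]phenyl}oct-7-yn-3-yl]oxy}silane | C#CCCC[C@@H](O[Si](C)(C)C(C)(C)C)CCc1ccc(O[Si](C(C)C)(C(C)C)C(C)C)cc1 | intermediate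
13 | dicyclohexyl[(1E,6R)-6-(tert-butyldimethylsilyloxy)-8-{4-[tri(propan-2-yl)silyloxy]phenyl}oct-1-en-1-yl]borane | B(C1CCCCC1)(C1CCCCC1)/C=C/CCC[C@@H](O[Si](C)(C)C(C)(C)C)CCc1ccc(O[Si](C(C)C)(C(C)C)C(C)C)cc1 | intermediate
14 | dicyclohexyl [(1E,6R)-6-(tert-butyldimethylsilyloxy)-8-{4-[tri(propan-2-yl)silyloxy]phenyl}oct-1-en-1-yl]boronate | B(OC1CCCCC1)(OC1CCCCC1)/C=C/CCC[C@@H](O[Si](C)(C)C(C)(C)C)CCc1ccc(O[Si](C(C)C)(C(C)C)C(C)C)cc1 | intermediate
15 | benzene-1,3-diol (resorcinol) | Oc1cccc(O)c1 | starting material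
16 | 1,3-bis(methoxymethoxy)benzene | COCOc1cccc(OCOC)c1 | intermediate
17 | 2-[3,5-bis(methoxymethoxy)phenyl]-4,4,5,5-tetramethyl-1,3,2-dioxaborolane | COCOc1cc(OCOC)cc(c1)B1OC(C)(C)C(C)(C)O1 | intermediate
18 | 3,5-bis(methoxymethoxy)phenol | COCOc1cc(O)cc(OCOC)c1 | intermediate
19 | 1-methoxy-3,5-bis(methoxymethoxy)benzene | COCOc1cc(OC)cc(OCOC)c1 | intermediate
20 | [4-methoxy-2,6-bis(methoxymethoxy)phenyl]lithium | [Li]c1c(OCOC)cc(OC)cc1OCOC | intermediate
21 | lithium (dimethylamino)[4-methoxy-2,6-bis(methoxymethoxy)phenyl]methanolate | [Li]OC(N(C)C)c1c(OCOC)cc(OC)cc1OCOC | intermediate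
22 | lithium (dimethylamino)[3-lithio-4-methoxy-2,6-bis(methoxymethoxy)phenyl]methanolate | [Li]OC(N(C)C)c1c(OCOC)cc(OC)c([Li])c1OCOC | intermediate
23 | 3-acetyl-4-methoxy-2,6-bis(methoxymethoxy)benzaldehyde | CC(=O)c1c(OC)cc(OCOC)c(C=O)c1OCOC | intermediate
24 | iodo{4-[tri(propan-2-yl)silyloxy]phenyl}magnesium | I[Mg]c1ccc(O[Si](C(C)C)(C(C)C)C(C)C)cc1 | intermediate
25 | 1-[3-(hydroxy{4-[tri(propan-2-yl)silyloxy]phenyl}methyl)-6-methoxy-2,4-bis(methoxymethoxy)phenyl]ethan-1-one (racemic) | CC(=O)c1c(OC)cc(OCOC)c(C(O)c2ccc(O[Si](C(C)C)(C(C)C)C(C)C)cc2)c1OCOC | intermediate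
26 | (2E)-3-(dimethylamino)-1-[3-(hydroxy{4-[tri(propan-2-yl)silyloxy]phenyl}methyl)-6-methoxy-2,4-bis(methoxymethoxy)phenyl]prop-2-en-1-one | CN(C)/C=C/C(=O)c1c(OC)cc(OCOC)c(C(O)c2ccc(O[Si](C(C)C)(C(C)C)C(C)C)cc2)c1OCOC | intermediate
27 | 8-(ethoxy{4-[tri(propan-2-yl)silyloxy]phenyl}methyl)-7-hydroxy-5-methoxy-4H-chromen-4-one (racemic) | CCOC(c1ccc(O[Si](C(C)C)(C(C)C)C(C)C)cc1)c1c(O)cc(OC)c2c(=O)ccoc12 | intermediate
28 | 5-methoxy-8-({4-[tri(propan-2-yl)silyloxy]phenyl}methylidene)-4H-chromene-4,7(8H)-dione | COC1=CC(=O)C(=Cc2ccc(O[Si](C(C)C)(C(C)C)C(C)C)cc2)C2=C1C(=O)C=CO2 | intermediate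
29 | 8-[(1S,2E,7R)-7-(tert-butyldimethylsilyloxy)-1,9-bis{4-[tri(propan-2-yl)silyloxy]phenyl}non-2-en-1-yl]-7-hydroxy-5-methoxy-4H-chromen-4-one | COc1cc(O)c([C@@H](/C=C/CCC[C@@H](O[Si](C)(C)C(C)(C)C)CCc2ccc(O[Si](C(C)C)(C(C)C)C(C)C)cc2)c2ccc(O[Si](C(C)C)(C(C)C)C(C)C)cc2)c2occc(=O)c12 | intermediate
30 | 8-[(1S,2E,7R)-7-(tert-butyldimethylsilyloxy)-1,9-bis{4-[tri(propan-2-yl)silyloxy]phenyl}non-2-en-1-yl]-5-methoxy-7-[tri(propan-2-yl)silyloxy]-4H-chromen-4-one | COc1cc(O[Si](C(C)C)(C(C)C)C(C)C)c([C@@H](/C=C/CCC[C@@H](O[Si](C)(C)C(C)(C)C)CCc2ccc(O[Si](C(C)C)(C(C)C)C(C)C)cc2)c2ccc(O[Si](C(C)C)(C(C)C)C(C)C)cc2)c2occc(=O)c12 | intermediate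
31 | {4-[tri(propan-2-yl)silyloxy]phenyl}lithium | [Li]c1ccc(O[Si](C(C)C)(C(C)C)C(C)C)cc1 | intermediate
32 | {4-[tri(propan-2-yl)silyloxy]phenyl}boronic acid | OB(O)c1ccc(O[Si](C(C)C)(C(C)C)C(C)C)cc1 | intermediate
33 | (2S)-8-[(1S,2E,7R)-7-(tert-butyldimethylsilyloxy)-1,9-bis{4-[tri(propan-2-yl)silyloxy]phenyl}non-2-en-1-yl]-5-methoxy-2-{4-[tri(propan-2-yl)silyloxy]phenyl}-7-[tri(propan-2-yl)silyloxy]-2,3-dihydro-4H-chromen-4-one | COc1cc(O[Si](C(C)C)(C(C)C)C(C)C)c([C@@H](/C=C/CCC[C@@H](O[Si](C)(C)C(C)(C)C)CCc2ccc(O[Si](C(C)C)(C(C)C)C(C)C)cc2)c2ccc(O[Si](C(C)C)(C(C)C)C(C)C)cc2)c2c1C(=O)C[C@@H](c1ccc(O[Si](C(C)C)(C(C)C)C(C)C)cc1)O2 | intermediate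
34 | (2S)-7-hydroxy-8-[(1S,2E,7R)-7-hydroxy-1,9-bis(4-hydroxyphenyl)non-2-en-1-yl]-2-(4-hydroxyphenyl)-5-methoxy-2,3-dihydro-4H-chromen-4-one | COc1cc(O)c([C@@H](/C=C/CCC[C@@H](O)CCc2ccc(O)cc2)c2ccc(O)cc2)c2c1C(=O)C[C@@H](c1ccc(O)cc1)O2 | target

**Totals**
Total steps: 20. Longest linear sequence: 13 (steps 1–9, 16, 17, 19, 20).

**Three steps most likely to fail**

Step 4 (proposed new method). The alkyl diazomethane may give low ee or decompose before insertion. The fallback sets C7′ with Enders' auxiliary and keeps the Baeyer–Villiger expansion; it sets out from 2 and rejoins at 8. Compound 2 (Mg, THF; then oxirane, cat. CuI) gives 2-{4-[tri(propan-2-yl)silyloxy]phenyl}ethanol F1, and I2/PPh3/imidazole converts it into 1-(2-iodoethyl)-4-[tri(propan-2-yl)silyloxy]benzene F2. Cyclopentanone and RAMP are condensed to cyclopentanone RAMP-hydrazone F3. Deprotonation with LDA (THF, 0 °C) and alkylation with F2 at −100 °C gives the alkylated RAMP-hydrazone F4, and two-phase saturated aqueous oxalic acid/Et2O releases 8 without racemisation. RAMP is chosen because SAMP gives (R)-2-methylcyclohexanone and here the new chain outranks the ring CH2, so the same topicity would be named S.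

Step 16. The chromone-fused phenol may ionise too slowly for the biphenol cycle, or the background reaction may erode the ee. The fallback forms the same bond by Lewis-acid SN1 alkenylation with a trifluoroborate and then separates the C1′ epimers; it sets out from 14 and 27 and rejoins at 30. Compound 14 with KHF2 (MeOH/H2O) gives potassium (E)-alkenyltrifluoroborate F5. F5 and 27 with BF3·OEt2 (MeCN/CH2Cl2, −20 °C) give 29 together with its (1′R)-epimer F6 in about equal amounts. The mixture is silylated as in step 17, and 30 is separated from its (1′R)-epimer F7 by preparative chiral SFC.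

Step 19. The electron-rich, 8-substituted chromone may be a poor acceptor for aryl–Rh, or ring-opening may compete. The fallback uses a copper-catalysed 1,4-addition of the aryl Grignard and separates the C2 epimers; it sets out from 30 and 24 and rejoins at 33. Compound 24 (3 equiv) with CuBr·SMe2 (THF, −40 °C) adds to 30 to give 33 and its (2R)-epimer F8, which are diastereomers differing next to the C8 substituent and are separated on silica. F8 is recycled by DBU-catalysed ring-opening/ring-closure through the 2′-oxidochalcone (toluene, 60 °C).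

**Further compounds**
F1 | step 4 | 2-{4-[tri(propan-2-yl)silyloxy]phenyl}ethanol | OCCc1ccc(O[Si](C(C)C)(C(C)C)C(C)C)cc1
F2 | step 4 | 1-(2-iodoethyl)-4-[tri(propan-2-yl)silyloxy]benzene | ICCc1ccc(O[Si](C(C)C)(C(C)C)C(C)C)cc1
F3 | step 4 | cyclopentanone RAMP-hydrazone, (2R)-N-cyclopentylidene-2-(methoxymethyl)pyrrolidin-1-amine | COC[C@H]1CCCN1N=C1CCCC1
F4 | step 4 | alkylated RAMP-hydrazone, (2R)-2-(methoxymethyl)-N-[(2R)-2-(2-{4-[tri(propan-2-yl)silyloxy]phenyl}ethyl)cyclopentylidene]pyrrolidin-1-amine | COC[C@H]1CCCN1N=C1CCC[C@@H]1CCc1ccc(O[Si](C(C)C)(C(C)C)C(C)C)cc1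
F5 | step 16 | potassium (E)-alkenyltrifluoroborate, potassium [(1E,6R)-6-(tert-butyldimethylsilyloxy)-8-{4-[tri(propan-2-yl)silyloxy]phenyl}oct-1-en-1-yl]trifluoroborate | [K+].F[B-](F)(F)/C=C/CCC[C@@H](O[Si](C)(C)C(C)(C)C)CCc1ccc(O[Si](C(C)C)(C(C)C)C(C)C)cc1
F6 | step 16 | (1′R)-epimer of 29, 8-[(1R,2E,7R)-7-(tert-butyldimethylsilyloxy)-1,9-bis{4-[tri(propan-2-yl)silyloxy]phenyl}non-2-en-1-yl]-7-hydroxy-5-methoxy-4H-chromen-4-one | COc1cc(O)c([C@H](/C=C/CCC[C@@H](O[Si](C)(C)C(C)(C)C)CCc2ccc(O[Si](C(C)C)(C(C)C)C(C)C)cc2)c2ccc(O[Si](C(C)C)(C(C)C)C(C)C)cc2)c2occc(=O)c12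
F7 | step 16 | (1′R)-epimer of 30, 8-[(1R,2E,7R)-7-(tert-butyldimethylsilyloxy)-1,9-bis{4-[tri(propan-2-yl)silyloxy]phenyl}non-2-en-1-yl]-5-methoxy-7-[tri(propan-2-yl)silyloxy]-4H-chromen-4-one | COc1cc(O[Si](C(C)C)(C(C)C)C(C)C)c([C@H](/C=C/CCC[C@@H](O[Si](C)(C)C(C)(C)C)CCc2ccc(O[Si](C(C)C)(C(C)C)C(C)C)cc2)c2ccc(O[Si](C(C)C)(C(C)C)C(C)C)cc2)c2occc(=O)c12
F8 | step 19 | (2R)-epimer of 33 | COc1cc(O[Si](C(C)C)(C(C)C)C(C)C)c([C@@H](/C=C/CCC[C@@H](O[Si](C)(C)C(C)(C)C)CCc2ccc(O[Si](C(C)C)(C(C)C)C(C)C)cc2)c2ccc(O[Si](C(C)C)(C(C)C)C(C)C)cc2)c2c1C(=O)C[C@H](c1ccc(O[Si](C(C)C)(C(C)C)C(C)C)cc1)O2
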